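## Analysis of the target

Compound 17 is a flavone: a benzo ring A fused to a 4-pyranone ring C (4H-chromen-4-one), with aryl ring B on C2. Ring A carries a free hydroxyl at C5, methoxy groups at C7 and C8 and a hydrogen at C6. Ring B carries four contiguous methoxy groups at C2'–C5' and a hydrogen at C6'. There is no stereocentre and no double-bond geometry to set, so every problem is one of regiochemistry and of telling seven oxygen atoms apart. The sensitive points are the six aryl methyl ethers (Lewis and Brønsted acids), the pyranone (a vinylogous ester that hydroxide opens) and the chelated 5-hydroxyl: once it is free, hot strong acid can open ring C and re-close it on the other oxygen (Wessely–Moser rearrangement), turning the 5,7,8 pattern into the 5,6,7 pattern. The real difficulty is ring A: C4a is flanked by two oxygen-bearing carbons, C5 and C8a. The oxygen on C8a must become ring oxygen O1 and the oxygen on C5 must end as the only free phenol, while both rings are too electron-rich for electrophilic chemistry to choose reliably between positions. The plan rests on C4 being a lone carbonyl carbon between C4a of ring A and the C3=C2 unit that bears ring B. C4 can therefore come from carbon monoxide, C3–C2–ring B from an arylacetylene, C4a from the carbon of an aryl iodide, and O1 from the phenol oxygen ortho to that iodide.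

## Retrosynthetic reasoning

**17 back to 16.** The O5–H bond is traced back to an O5–benzyl bond, giving the 5-benzyloxy flavone 16. A benzyl ether is the one ether among seven that can be removed while six methyl ethers stay. The same group keeps O5 silent during ring closure, so that O1 can only come from the other oxygen next to C4a. The forward step must cleave a benzyl ether peri to the C4 carbonyl without touching a methyl ether and without hot acid.

**16 back to 8, 12 and 13.** Three bonds of ring C are cut: C4a–C4, C4–C3 and O1–C2. This releases the iodophenol 8, the arylacetylene 12 and carbon monoxide 13. The cut is made here because C4 is a one-carbon unit between an sp2 carbon and an alkyne-derived two-carbon unit, so the ring can be assembled in one palladium-catalysed operation from three simple pieces, and ring B arrives complete. The C–I bond of 8 marks C4a, which no electrophilic acylation of this ring could do reliably. In the forward direction the aroyl–alkyne coupling must give the hydroxy ynone 14, and the secondary amine used as base must turn 14 into the enaminone 15, so that the phenol oxygen closes the six-membered ring at C2. Insertion of 13 has to come before alkyne transfer, and six-membered closure has to beat five-membered closure.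

**8 back to 7 and 5.** The free hydroxyl of 8 is masked as a methoxymethyl ether (7), and the C–I bond of 7 is cut to give the arene 5 through the aryllithium 6. Electrophilic iodination of a phenol of this type cannot distinguish the position ortho to the hydroxyl from the one para to it. Deprotonation directed by the chelating acetal oxygen can: the carbon between the acetal oxygen and the benzyloxy group is the most acidic ring C–H. The acetal is thus both directing group and temporary mask of the future O1.

**5 back to 4, 2 and 1.** The benzyl ether of 5 is cut to the phenol 4. The C–O bond of 4 at the future C5 is traced, through the formate 3, to the formyl carbon of the aldehyde 2 by an aryl migration to oxygen. Aldehyde 2 is the acetal of the purchasable hydroxy aldehyde 1. Compound 1 already holds the two methoxy groups and the neighbouring hydroxyl in the right order, so no carbon–halogen to carbon–oxygen conversion is needed. The order of protection encodes the regiochemistry of the flavone: the acetal goes on the hydroxyl that sits next to a methoxy group (future O1), the benzyl group on the hydroxyl made later (future O5).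

**12 back to 11 and 9.** The triple bond of 12 is cut to the aldehyde 11 by a one-carbon homologation. The formyl group of 11 is removed to give the symmetric tetramethoxybenzene 9 through the aryllithium 10. The two ring hydrogens of 9 are equivalent, so this branch has no regiochemical question.

## Alternatives that were turned down

**Alternative 1: ring B by chromium carbene benzannulation.**
- Disconnection: ring B is cut at C5'–C6', C1'–C2' and C2'–C3'. The pieces are the ethynylchromone A2 (2-ethynyl-5-hydroxy-7,8-dimethoxy-4H-chromen-4-one), the carbene complex A3, Cr(CO)5[C(OMe)C(OMe)=CH(OMe)] (zerovalent chromium), and one CO ligand.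
- Forward key step: heating A2 with A3 in THF (Dötz benzannulation) would insert the alkyne and one CO and close ring B as the 2'-phenol A1. A final O-methylation of the 2'-hydroxyl in the presence of the chelated 5-hydroxyl would give 17.
- For it: ring B is built with full positional control, and the 2'-oxygen appears as a distinct free phenol.
- Against it: that distinction is not needed here, because all four ring B oxygens are methyl ethers and the ring can be bought as 9. A3 is an electron-rich, labile β-alkoxyvinyl carbene used stoichiometrically. A2 is an electron-poor alkyne and a doubly activated acceptor, the kind of partner that diverts this benzannulation into non-phenolic products. A2 still needs the whole ring A/ring C problem solved beforehand, by a chromone synthesis of several steps.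
- Comparison: on ring B regiocontrol the two routes are equal. The chosen route spends its key step on ring C, the bond set that actually joins the two halves, uses a catalytic metal and is several steps shorter.

**Alternative 2: biomimetic Claisen folding of ring A on a pyranone.**
- Disconnection: ring A is cut at C6–C7, leading to the racemic pyranone A5 (methyl 2-[3-acetyl-4-oxo-6-(2,3,4,5-tetramethoxyphenyl)-4H-pyran-2-yl]-2-methoxyacetate).
- Forward key step: LiN(SiMe3)2 would enolise the acetyl methyl group, the enolate would attack the ester carbonyl of the arm, and enolisation would aromatise ring A to the 5,7-diol A4. Selective 7-O-methylation (the chelated 5-hydroxyl is the less reactive) would give 17.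
- For it: this alternative is stronger than the chosen route on ring A regiochemistry. The oxygen pattern is written into an open chain, O1 is in place from the start and the 8-methoxy group is fixed in the arm. No O1/O5 differentiation, directed metalation or transition metal is needed.
- Against it: the most acidic proton of A5 is on the arm carbon (α to the ester, to a methoxy group and vinylogously to the pyranone carbonyl), so the productive acetyl enolate requires a dianion. The 4-pyranone can be opened by the base. A5 itself needs a long polycarbonyl assembly in which every intermediate has several ways to cyclise.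
- Comparison: the risk would be spread over many steps instead of sitting in one. The chosen route offers two short branches from purchasable arenes and a single demanding step.

**Alternative 3: Friedel–Crafts ring closure of a 3-aryloxycinnamic acid.**
- Disconnection: ring C is cut at C4–C4a, leading to the acid A7 ((Z)-3-(2,3,4,5-tetramethoxyphenyl)-3-(2,3,5-trimethoxyphenoxy)prop-2-enoic acid). A7 would come from conjugate addition of the phenol A8 (2,3,5-trimethoxyphenol) to the propiolate A9 (methyl 3-(2,3,4,5-tetramethoxyphenyl)prop-2-ynoate) and saponification.
- Forward key step: P2O5 in MeSO3H would activate the acid and the acylium carbon would attack the only free position ortho to the aryloxy oxygen, giving the heptamethoxyflavone A6. Peri-selective 5-O-demethylation would give 17.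
- For it: it is at least as short as the chosen route, needs no CO pressure and no palladium, and the ring A regiochemistry is unambiguous. On step economy and simplicity it is equal or better.
- Against it: the ring closure runs in a strongly acidic, dehydrating medium on a substrate with seven methyl ethers and a push–pull enol ether. Acid can cleave the aryloxy–vinyl bond. It can also equilibrate the alkene geometry, after which the acylium is cis to ring B and can close a five-membered ring at C6'; ring B is as nucleophilic as ring A. The O5/other-oxygen differentiation is left to a final selective demethylation, and A8 is not a commodity phenol.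
- Comparison: the chosen route offers a ring closure under basic, non-ionising conditions. The bond to ring A is fixed by a C–I bond, so ring B cannot compete, and O5 is told apart by a benzyl ether instead of by relative rates of demethylation.

Key step: step 8

Remark: 1 and 9 are taken as purchasable. The E geometry drawn for the transient enaminone 15 is the one expected for a secondary-amine adduct and has no bearing on the product.

## Route

Step 1
Reactants: 1 3-hydroxy-4,5-dimethoxybenzaldehyde
Product: 2 3,4-dimethoxy-5-(methoxymethoxy)benzaldehyde
Conditions: MOMCl, i-Pr2NEt, CH2Cl2, 0 °C → rt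
Reagents that add atoms: chloromethyl methyl ether, COCCl
Why: O-alkylation of the phenoxide by the reactive α-chloro ether (MOM protection). The acetal masks the hydroxyl that will become O1 and later directs the lithiation.

Step 2
Reactants: 2 3,4-dimethoxy-5-(methoxymethoxy)benzaldehyde
Product: 4 3,4-dimethoxy-5-(methoxymethoxy)phenol, via aryl formate 3 (not isolated)
Conditions: mCPBA, CH2Cl2, 0 °C → rt; aq NaHCO3 wash; then K2CO3 (cat.), MeOH, rt
Reagents that add atoms: meta-chloroperoxybenzoic acid, OOC(=O)c1cccc(Cl)c1
Why: Baeyer–Villiger (Dakin-type) oxidation: in the Criegee adduct the electron-rich trioxygenated aryl group migrates in preference to hydride and gives formate 3, which mild methanolysis converts to phenol 4. The acetal should tolerate the weakly acidic peracid and the basic methanolysis.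

Step 3
Reactants: 4 3,4-dimethoxy-5-(methoxymethoxy)phenol
Product: 5 5-(benzyloxy)-1,2-dimethoxy-3-(methoxymethoxy)benzene
Conditions: BnBr, K2CO3, DMF, rt
Reagents that add atoms: benzyl bromide, BrCc1ccccc1
Why: Williamson etherification of the phenoxide with a benzylic bromide. The benzyl group goes onto the oxygen that will become O5.

Step 4
Reactants: 5 5-(benzyloxy)-1,2-dimethoxy-3-(methoxymethoxy)benzene
Product: 7 1-(benzyloxy)-2-iodo-4,5-dimethoxy-3-(methoxymethoxy)benzene, via aryllithium 6 (not isolated)
Conditions: n-BuLi, THF, 0 °C; then I2, THF, −78 °C → rt; aq Na2S2O3
Reagents that add atoms: iodine, II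
Why: Directed ortho-metalation: the ring C–H flanked by the chelating acetal oxygen and the benzyloxy oxygen is the most acidic and gives 6, which iodine traps. The other flanked position lacks the acetal chelation, and at 0 °C ring lithiation should outrun deprotonation of the benzylic CH2.

Step 5
Reactants: 7 1-(benzyloxy)-2-iodo-4,5-dimethoxy-3-(methoxymethoxy)benzene
Product: 8 3-(benzyloxy)-2-iodo-5,6-dimethoxyphenol
Conditions: HCl (3 M aq), MeOH, 40 °C
Reagents that add atoms: none
Why: Acid-catalysed acetal exchange with methanol removes the MOM group. Benzyl and methyl ethers are stable to dilute acid, and the mild temperature should limit protodeiodination of the electron-rich ring.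

Step 6
Reactants: 9 1,2,3,4-tetramethoxybenzene
Product: 11 2,3,4,5-tetramethoxybenzaldehyde, via aryllithium 10 (not isolated)
Conditions: n-BuLi, TMEDA, THF, 0 °C → rt; DMF, 0 °C; aq HCl
Reagents that add atoms: N,N-dimethylformamide, CN(C)C=O
Why: Directed ortho-lithiation followed by formylation with DMF. The two ring hydrogens of 9 are equivalent and each lies ortho to a methoxy group, so only one aldehyde can form.

Step 7
Reactants: 11 2,3,4,5-tetramethoxybenzaldehyde
Product: 12 1-ethynyl-2,3,4,5-tetramethoxybenzene
Conditions: dimethyl (1-diazo-2-oxopropyl)phosphonate, K2CO3, MeOH, rt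
Reagents that add atoms: dimethyl (1-diazo-2-oxopropyl)phosphonate, CC(=O)C(=[N+]=[N-])P(=O)(OC)OC
Why: Seyferth–Gilbert homologation in the Ohira–Bestmann variant: methanolysis of the reagent gives the diazomethylphosphonate anion, which adds to the aldehyde, eliminates phosphate, loses N2 and gives the terminal alkyne by 1,2-hydrogen shift. The mild base suits this non-enolisable, electron-rich aldehyde.

Step 8
Reactants: 8 3-(benzyloxy)-2-iodo-5,6-dimethoxyphenol; 12 1-ethynyl-2,3,4,5-tetramethoxybenzene; 13 carbon monoxide
Product: 16 5-(benzyloxy)-7,8-dimethoxy-2-(2,3,4,5-tetramethoxyphenyl)-4H-chromen-4-one, via ynone 14 (not isolated), via enaminone 15 (not isolated)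
Conditions: PdCl2(PPh3)2 (5 mol %), CO (10 bar), Et2NH, 100 °C
Reagents that add atoms: none
Why: PdCl2(PPh3)2 (divalent palladium) is reduced in the amine/CO medium to zerovalent palladium, which inserts into the C–I bond of 8 at the carbon that becomes C4a. The electron-rich aryl group then migrates to coordinated 13 to give an aroylpalladium iodide (C4a–C4). The acetylide formed from 12 and diethylamine replaces iodide and reductive elimination forms C4–C3, giving ynone 14. Diethylamine adds to the β-carbon of 14 to give enaminone 15, and the phenol oxygen attacks the same carbon and expels the amine; this oxa-Michael addition–elimination forms O1–C2 and closes ring C in the 6-endo sense (6-endo-dig with respect to 14). The closest known reaction type is the palladium-catalysed carbonylative Sonogashira coupling of 2-iodophenols with terminal alkynes with cyclisation in the same pot to flavones. No stereocentre is formed. Three selectivities are needed: CO insertion before alkyne transfer, favoured by CO pressure, the absence of copper and the electron-rich aryl group; six-membered over five-membered (aurone) closure, secured by the passage through 15, which directs the oxygen to C2; and the ring A pattern, secured because the only free hydroxyl ortho to iodine is the one next to the C8 methoxy group while O5 is benzylated, so only the 5,7,8 arrangement can arise.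

Step 9
Reactants: 16 5-(benzyloxy)-7,8-dimethoxy-2-(2,3,4,5-tetramethoxyphenyl)-4H-chromen-4-one
Product: 17 5-hydroxy-7,8-dimethoxy-2-(2,3,4,5-tetramethoxyphenyl)-4H-chromen-4-one
Conditions: BCl3 (1 M in CH2Cl2), pentamethylbenzene, CH2Cl2, −78 °C; then MeOH, aq NaHCO3
Reagents that add atoms: none
Why: Lewis-acid debenzylation: BCl3 is held between the C4 carbonyl oxygen and O5, the benzyl–oxygen bond ionises at −78 °C, and pentamethylbenzene traps the benzyl cation so that the electron-rich rings are not C-benzylated. Unchelated methyl ethers should not be cleaved at this temperature, and the chelated 5-hydroxyl is released on work-up.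

## Compound list

1 | 3-hydroxy-4,5-dimethoxybenzaldehyde | COc1cc(C=O)cc(O)c1OC | starting material
2 | 3,4-dimethoxy-5-(methoxymethoxy)benzaldehyde | COCOc1cc(C=O)cc(OC)c1OC | intermediate
3 | 3,4-dimethoxy-5-(methoxymethoxy)phenyl formate | COCOc1cc(OC=O)cc(OC)c1OC | intermediate (not isolated)
4 | 3,4-dimethoxy-5-(methoxymethoxy)phenol | COCOc1cc(O)cc(OC)c1OC | intermediate
5 | 5-(benzyloxy)-1,2-dimethoxy-3-(methoxymethoxy)benzene | COCOc1cc(OCc2ccccc2)cc(OC)c1OC | intermediate
6 | [6-(benzyloxy)-3,4-dimethoxy-2-(methoxymethoxy)phenyl]lithium | [Li]c1c(OCOC)c(OC)c(OC)cc1OCc1ccccc1 | intermediate (not isolated)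
7 | 1-(benzyloxy)-2-iodo-4,5-dimethoxy-3-(methoxymethoxy)benzene | COCOc1c(I)c(OCc2ccccc2)cc(OC)c1OC | intermediate
8 | 3-(benzyloxy)-2-iodo-5,6-dimethoxyphenol | COc1cc(OCc2ccccc2)c(I)c(O)c1OC | intermediate
9 | 1,2,3,4-tetramethoxybenzene | COc1ccc(OC)c(OC)c1OC | starting material
10 | (2,3,4,5-tetramethoxyphenyl)lithium | [Li]c1cc(OC)c(OC)c(OC)c1OC | intermediate (not isolated)
11 | 2,3,4,5-tetramethoxybenzaldehyde | COc1cc(C=O)c(OC)c(OC)c1OC | intermediate
12 | 1-ethynyl-2,3,4,5-tetramethoxybenzene | C#Cc1cc(OC)c(OC)c(OC)c1OC | intermediate
13 | carbon monoxide | [C-]#[O+] | starting material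
14 | 1-[6-(benzyloxy)-2-hydroxy-3,4-dimethoxyphenyl]-3-(2,3,4,5-tetramethoxyphenyl)prop-2-yn-1-one | COc1cc(C#CC(=O)c2c(O)c(OC)c(OC)cc2OCc2ccccc2)c(OC)c(OC)c1OC | intermediate (not isolated)
15 | (E)-1-[6-(benzyloxy)-2-hydroxy-3,4-dimethoxyphenyl]-3-(diethylamino)-3-(2,3,4,5-tetramethoxyphenyl)prop-2-en-1-one | CCN(CC)/C(=C/C(=O)c1c(O)c(OC)c(OC)cc1OCc1ccccc1)c1cc(OC)c(OC)c(OC)c1OC | intermediate (not isolated)
16 | 5-(benzyloxy)-7,8-dimethoxy-2-(2,3,4,5-tetramethoxyphenyl)-4H-chromen-4-one | COc1cc(-c2cc(=O)c3c(OCc4ccccc4)cc(OC)c(OC)c3o2)c(OC)c(OC)c1OC | intermediate
17 | 5-hydroxy-7,8-dimethoxy-2-(2,3,4,5-tetramethoxyphenyl)-4H-chromen-4-one | COc1cc(-c2cc(=O)c3c(O)cc(OC)c(OC)c3o2)c(OC)c(OC)c1OC | target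

## Step count and least certain steps

Total: 9 steps. Longest linear sequence: 7 steps (steps 1–5, 8, 9); the alkyne branch contributes steps 6 and 7.

**Step 8 (key step).** The C–I bond of 8 is flanked by two oxygen substituents and sits on an electron-rich ring, so oxidative addition and the later steps on palladium may be slow. Three processes can then take over:
- alkyne transfer before CO insertion, followed by five-membered closure of the resulting alkynylphenol;
- capture of the aroylpalladium species by diethylamine (aminocarbonylation);
- consumption of 12 by oligomerisation or hydroamination while the catalyst precipitates.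

Fallback, without palladium or CO, setting out from 5 and 11 and returning at 16: 5 is lithiated as in step 4 to 6 and quenched with N-methoxy-N-methylacetamide to give 1-[6-(benzyloxy)-3,4-dimethoxy-2-(methoxymethoxy)phenyl]ethan-1-one F1. HCl in MeOH removes the acetal to give 1-[6-(benzyloxy)-2-hydroxy-3,4-dimethoxyphenyl]ethan-1-one F2. Claisen–Schmidt condensation of F2 with 11 (KOH, EtOH, rt) gives (E)-1-[6-(benzyloxy)-2-hydroxy-3,4-dimethoxyphenyl]-3-(2,3,4,5-tetramethoxyphenyl)prop-2-en-1-one F3. Oxidative cyclisation of this 2'-hydroxychalcone with I2 (cat.) in DMSO at 120 °C gives 16. The ring closure again can only use the single free hydroxyl.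

**Step 4.** Deprotonation at the benzylic CH2 of the benzyl ether (followed by [1,2]-Wittig rearrangement), or lithiation at the other doubly flanked ring position, would erode the yield. An iodide at the wrong position cannot annulate later, so the loss would be of material and not of regiochemical purity.

Fallback, setting out from 5 and returning at 8: the acetal of 5 is removed first (HCl, MeOH) to give 5-(benzyloxy)-2,3-dimethoxyphenol F4. F4 is iodinated under phenoxide- or amine-mediated conditions that favour the position ortho to the free hydroxyl (I2, morpholine, or BnMe3N ICl2 with NaHCO3 in CH2Cl2–MeOH), giving 8 directly. Iodination para to the hydroxyl is the expected competing process and would need chromatographic removal.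

**Step 5.** The iodinated carbon lies between two oxygens and para to a third, so ipso-protonation with loss or migration of iodine can compete with acetal cleavage in acid.

Fallback, setting out from 7 and returning at 14 and then 16: the iodide 7 is taken with 12 and 13 into a carbonylative Sonogashira coupling that stops at the ketone (PdCl2(PPh3)2, CuI, Et3N, CO 1 atm, THF, rt), giving 1-[6-(benzyloxy)-3,4-dimethoxy-2-(methoxymethoxy)phenyl]-3-(2,3,4,5-tetramethoxyphenyl)prop-2-yn-1-one F5. The acetal is removed only now, when no C–I bond is left (HCl, MeOH), to give 14. Et2NH in EtOH closes 14 through 15 to 16.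

**Step 9.** On warming or with excess BCl3, cleavage of a methyl ether within the vicinal dimethoxy arrays (C7/C8, C2'–C5') can begin. If the benzyl cation is not trapped, Friedel–Crafts benzylation of ring B at C6' or of ring A at C6 can occur.

Fallback, setting out from 16 and returning at 17: hydrogenolysis of the benzylic C–O bond (H2 1 atm, Pd/C (palladium on carbon), EtOAc–THF, rt). This is a reductive cleavage on the metal surface that involves no Lewis acid and no cation, so its failure modes do not overlap with those of BCl3. It is stopped at consumption of 16 to spare the C2=C3 bond.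

## Further compounds

F1 | step 8 | 1-[6-(benzyloxy)-3,4-dimethoxy-2-(methoxymethoxy)phenyl]ethan-1-one | CC(=O)c1c(OCOC)c(OC)c(OC)cc1OCc1ccccc1
F2 | step 8 | 1-[6-(benzyloxy)-2-hydroxy-3,4-dimethoxyphenyl]ethan-1-one | CC(=O)c1c(O)c(OC)c(OC)cc1OCc1ccccc1
F3 | step 8 | (E)-1-[6-(benzyloxy)-2-hydroxy-3,4-dimethoxyphenyl]-3-(2,3,4,5-tetramethoxyphenyl)prop-2-en-1-one | COc1cc(/C=C/C(=O)c2c(O)c(OC)c(OC)cc2OCc2ccccc2)c(OC)c(OC)c1OC
F4 | step 4 | 5-(benzyloxy)-2,3-dimethoxyphenol | COc1cc(OCc2ccccc2)cc(O)c1OC
F5 | step 5 | 1-[6-(benzyloxy)-3,4-dimethoxy-2-(methoxymethoxy)phenyl]-3-(2,3,4,5-tetramethoxyphenyl)prop-2-yn-1-one | COCOc1c(C(=O)C#Cc2cc(OC)c(OC)c(OC)c2OC)c(OCc2ccccc2)cc(OC)c1OC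
F0 | step 9 | none | none
A1 | alternative 1 | 5-hydroxy-2-(2-hydroxy-3,4,5-trimethoxyphenyl)-7,8-dimethoxy-4H-chromen-4-one | COc1cc(-c2cc(=O)c3c(O)cc(OC)c(OC)c3o2)c(O)c(OC)c1OC
A2 | alternative 1 | 2-ethynyl-5-hydroxy-7,8-dimethoxy-4H-chromen-4-one | C#Cc1cc(=O)c2c(O)cc(OC)c(OC)c2o1
A3 | alternative 1 | pentacarbonyl{[(Z)-1,2-dimethoxyvinyl](methoxy)carbene}chromium, Cr(CO)5[C(OMe)C(OMe)=CH(OMe)] | CO/C=C(\OC)C(OC)=[Cr](=C=O)(=C=O)(=C=O)(=C=O)=C=O
A4 | alternative 2 | 5,7-dihydroxy-8-methoxy-2-(2,3,4,5-tetramethoxyphenyl)-4H-chromen-4-one | COc1cc(-c2cc(=O)c3c(O)cc(O)c(OC)c3o2)c(OC)c(OC)c1OC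
A5 | alternative 2 | methyl 2-[3-acetyl-4-oxo-6-(2,3,4,5-tetramethoxyphenyl)-4H-pyran-2-yl]-2-methoxyacetate (racemic) | COC(=O)C(OC)c1oc(-c2cc(OC)c(OC)c(OC)c2OC)cc(=O)c1C(C)=O
A6 | alternative 3 | 5,7,8-trimethoxy-2-(2,3,4,5-tetramethoxyphenyl)-4H-chromen-4-one | COc1cc(-c2cc(=O)c3c(OC)cc(OC)c(OC)c3o2)c(OC)c(OC)c1OC
A7 | alternative 3 | (Z)-3-(2,3,4,5-tetramethoxyphenyl)-3-(2,3,5-trimethoxyphenoxy)prop-2-enoic acid | OC(=O)/C=C(\Oc1cc(OC)cc(OC)c1OC)c1cc(OC)c(OC)c(OC)c1OC
A8 | alternative 3 | 2,3,5-trimethoxyphenol | COc1cc(O)c(OC)c(OC)c1
A9 | alternative 3 | methyl 3-(2,3,4,5-tetramethoxyphenyl)prop-2-ynoate | COC(=O)C#Cc1cc(OC)c(OC)c(OC)c1OC
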